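The earlier runs and the new flask were computed on assumed constants; noise was put on by code.

Count the partner.

the same everywhere: free catalyst 0.79 mM; second catalyst 1.2 mM
- epsilon: substrate 0.79 M; partner 0.36 M; temperature 25 °C; run made earlier
- alpha: substrate 0.79 M; partner 0.53 M; temperature 40 °C; run made earlier
- zeta: substrate 1.6 M; partner 0.711 M; temperature 25 °C; run made earlier
- south: substrate 0.79 M; partner 0.711 M; temperature 50 °C; time 4.0 d
- east: substrate 0.79 M; partner 0.711 M; temperature 30 °C; time 4.0 d
- north-west: substrate 0.79 M; partner 0.711 M; at 30 °C until 50 h, from then on at 50 °C; time 4.0 d

| run | time / d | target / % |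
|---|---|---|
| epsilon | 0.625 | 2.4 |
| epsilon | 1.67 | 6.1 |
| epsilon | 3.00 | 12.2 |
| epsilon | 4.00 | 14.1 |
| epsilon | 8.00 | 21.1 |
| epsilon | 10.0 | 23.7 |
| alpha | 0.833 | 11.0 |
| alpha | 1.25 | 14.3 |
| alpha | 2.08 | 18.2 |
| alpha | 2.50 | 21.4 |
| alpha | 4.00 | 24.1 |
| alpha | 5.00 | 24.2 |
| zeta | 0.833 | 4.2 |
| zeta | 3.00 | 12.4 |
| zeta | 6.00 | 19.3 |
| zeta | 8.00 | 20.8 |
| zeta | 10.0 | 22.0 |

(readings scatter by 0.5 percentage points)

- the analysis behind the earlier runs scatters by 0.5 percentage points, standard deviation

1. the best flask by amount of target, in percent of the substrate charged; "all alike" if 1.5 percentage points covers them all (south / east / north-west / all alike)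
2. amount of target at the end, in percent of the substrate charged, south
3. amount of target at the end, in percent of the substrate charged, east
4. amount of target at the end, in percent of the substrate charged, north-west

Hanna reads these flasks as a race: partner is the reagent charged in the smaller amount, so with one partner per target they can climb to 90.0% of the substrate charged, and since alpha at 40 °C stood at 24.1% after 4.00 d while epsilon at 25 °C needed 10.0 d for 23.7%, she backs south at 50 °C, although alpha also held more partner.

Marek writes the balance of that same partner, charge minus target formed, and finds that alpha, flat at 24.2%, still holds 63.9% of its partner, so he takes it that a rival route consumes the substrate. Zeta had twice the substrate of epsilon, yet with c_partner/c_substrate nearly equal, 0.444 against 0.456, it ended at 22.0% against 23.7%, which suggests that the split follows that ratio.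

So Marek divides target over non-target, y/(1−y), by c_partner/c_substrate, and reads 0.682 from epsilon and 0.635 from zeta. Their mean, 0.658, is what he calls the pull, the target won per substrate lost for each unit of that charge ratio, a kind of selectivity factor. Alpha reads only 0.476, so heat weakens the pull.

I side with Marek and, rather than guess how the fall runs between the two temperatures, I use both readings as a bracket: at the charge ratio of the new flasks, the pull gives a finished yield of 37.2%, and alpha's reading gives 30.0%. So I place a finished east at 30 °C between these two figures and south, hotter than alpha, below 30.0%, though east should fall short of its range in 4.0 d, as epsilon was still rising at its last reading; north-west spends its substrate-rich stage cool and finishes hot, so I put it first.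

The forecast gave 21.5% for south, 24% for east and 27% for north-west, with north-west best, judging that “Deactivation seems more temperature-sensitive than reaction”, and its east lies below my 30.0% for a finished flask.

The flasks give 23.8% for south, 27.7% for east and 31.1% for north-west, so north-west is best.

    substrate + free catalyst → free catalyst + intermediate (k = 150 M⁻¹ h⁻¹, Ea = 58.0 kJ mol⁻¹)
    substrate + intermediate → side product (k = 1.20 M⁻¹ h⁻¹, Ea = 75.0 kJ mol⁻¹)
    partner + second catalyst + intermediate → second catalyst + target (k = 160 M⁻² h⁻¹, Ea = 50.0 kJ mol⁻¹)
    (constants at 50 °C)

South ends with substrate at 0% and free catalyst at 100%, and the main reason for its low target is the passing of substrate + intermediate into side product: without that step south reaches 86.6%. Hanna's race belongs to a flask stopped with substrate still standing, such as the neighbour of east with 3.2 × 10⁻⁴ M free catalyst, which ends at 16.3% with 16.8% of its substrate left. East left for 40.0 d gives 33.4%, inside the bracket of 30.0% to 37.2%, and for the neighbour of east with 0.20 M substrate the same bracket runs from 62.8% to 70.1%, where that flask holds 54.5% target and a further 11.1% as substrate and intermediate.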